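## Structural features

The target is an unsymmetrical C–O–C biflavonoid. A (2S)-flavanone (rings A and C, with 4-hydroxyphenyl ring B on C2) is joined through the oxygen on C6 of its ring A to C4''' of the para-phenylene ring of a 5'',7''-dihydroxyflavone. Ring A of the flavanone carries four oxygens in a row: O1 on C8a, the 5-OH chelated to the C4 carbonyl, the 6-aryloxy group and the 7-OMe. The diaryl ether oxygen is therefore flanked on both sides, and the single methyl ether must be told apart from four free phenols. C2 is the only stereocentre; it has no stereogenic neighbour, is benzylic, bears O1 and lies β to the ketone. The flavanone is therefore the fragile part: base, or strong acid acting on an electron-rich ring B, opens ring C to the chalcone (retro-oxa-Michael) and racemises C2, most easily once 4'-OH and 5-OH are free. Further sensitive points are the C2''=C3'' enone of the flavone towards hydride and carbon nucleophiles, and the ready polymerisation of 4-vinylphenol. The real difficulties are the di-ortho-substituted diaryl ether and the enantioselective creation of C2 in a molecule that tolerates no base afterwards. The key step uses the fact that ring C is a six-membered oxygen ring fused to electron-rich ring A: O1–C8a–C4a–C4 is the hetero-diene of an ortho-quinone methide and C2–C3 with ring B is the vinyl group of 4-vinylphenol, so O1–C2 and C3–C4 can be made in one cycloaddition that also sets C2.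

## Logic of the disconnections

19 ⇒ 17 (through 18). The two O–CH2Ph bonds on the flavone, the O–CH3 bond at C5 and the O–acetyl bond at 4'-O are re-formed. Every phenol that could interfere with an oxidant or help C2 to ionise stays masked until the last operation, and the C5 methyl is the only methyl ether peri to the C4 carbonyl. The gain is a precursor without free phenols. The demand is that one Lewis acid distinguishes C5–OMe from C7–OMe and that the ester leaves under acid, because base opens ring C.

17 ⇒ 15. The C4 ketone is traced back to C4(H)–OMe. A benzylic methyl ether on C4 is what an ortho-quinone methide cycloaddition delivers, and it already holds C4 at the oxidation level of an aldehyde. The gain is that no β-aryloxy ketone exists before this point. The demand is that hydride leaves from C4 and not from C2.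

15 ⇒ 14. The O–acetyl bond at 4'-O is cut. The free phenol is needed in the ring-forming step but is a liability afterwards, since it makes C2–H easy to oxidise or ionise. The demand is only a chemoselective acylation of the one free hydroxyl.

14 ⇒ 11 + 12. O1–C2 and C3–C4 are cut. The cut divides the molecule into a salicylaldehyde that carries the finished flavone and a purchasable styrene, and it removes ring C and both stereocentres at once. The forward step must control the face of the styrene with a chiral acid, follow the polarity of the two partners, and find only one phenol ortho to the aldehyde; the second ortho oxygen of 11 is therefore kept as a methyl ether.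

11 ⇒ 9. The aryl–CHO bond ortho to the phenol is cut. The phenol 9 has two identical ortho positions, so no regiochemical question arises. The demand is ortho-selective formylation without touching the benzyloxy-substituted flavone ring.

9 ⇒ 7. The aryl C–OH bond is traced back to aryl C–CHO. The formyl group makes the ring A piece a commercial aldehyde. The demand is aryl rather than hydride migration in the peracid oxidation.

7 ⇒ 5 + 6. The diaryl ether bond O–C4''' is cut. This is the most convergent cut, dividing the biflavonoid into its two halves. The demand is that a hindered phenoxide displaces a fluoride activated only through the flavone enone.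

5 ⇒ 4. The O1''–C2'' bond and the C2''=C3'' unsaturation are removed. The demand is an oxidative cyclisation that spares the benzyl ethers and the aryl fluoride.

4 ⇒ 2 + 3. The Cα=Cβ bond of the enone is cut. The demand is an aldol condensation mild enough that the fluoride is not displaced by the base.

2 ⇒ 1. Two O–benzyl bonds are cut. The demand is that the hydrogen-bonded ortho hydroxyl remains free for the later ring closure.

## Other disconnections considered

Alternative 1: The cut is through the ring bonds C2'''–C3''' and C4'''–C5''' of the para-phenylene ring, which would be assembled around an existing aryl–O bond. In the forward step the aryl ethynyl ether A1 would react as the electron-rich 2π partner across C3 and C6 of the 2-pyranone A2. The bridged lactone would then decarboxylate to the para-aryloxybenzoate A3.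
- In favour: the hindered diaryl ether is never made by substitution at an aromatic carbon. The para pattern follows from polarity, the unsubstituted alkyne carbon of A1 bonding to the most electrophilic carbon, C6, of A2. No metal is needed. On this point the alternative is better than step 4 of the chosen plan.
- Against: a benzene ring that can be bought with the right substitution (as 3) is built from scratch. A1 needs about three steps from the phenol and is sensitive to hydration and heat, while the cycloaddition needs heating. A3 must still be converted into the flavone, deprotected and formylated, after which the same construction of ring C is needed; the alternative does nothing for C2.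
- Comparison: structurally it solves only the ether problem. Mechanistically both plans rest on a polarity-controlled cycloaddition, which makes them equal in kind. In step economy the alternative is longer by roughly four steps to an analogue of 9. The ester of A3 is an equal starting point for the flavone compared with the chalcone route of steps 2 and 3.

Alternative 2: The cut is at C4a''–C5'' of the flavone, so its phloroglucinol ring is unravelled to a 4-pyranone carrying a masked keto-acyl side chain, the acyl dioxanedione A4. Heating A4 would fragment the dioxanedione ring. The resulting acylketene, as its dienol, would close onto the α-carbon of the pyranone and tautomerise to the 5,7-dihydroxyflavone A5.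
- In favour: the step is thermal, neutral and reagent-free, and it follows a polyketide-like folding. It delivers the 5'',7''-diol without protecting groups, so step 1 and the two debenzylations of step 10 would not be needed. In protecting-group economy at the flavone the alternative is better.
- Against: A4 needs a 2-aryl-6-methyl-4-pyranone and a side-chain homologation, about five to six steps against three steps to 5. The acylketene may close through oxygen to a pyranone or be captured by any hydroxyl instead of forming the C–C bond. The free phloroglucinol ring of A5 would compete in the later ortho-formylation, so protection would return. C2 is again not addressed.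
- Comparison: structurally it builds a ring that is available in 1. Mechanistically it carries a selectivity risk between C- and O-closure that steps 2 and 3 do not have. In step economy it is longer. It is equal to the chosen plan in that the diaryl ether would still be made by a separate substitution.

Alternative 3: The cut is at C4a–C5 and C8–C8a, so ring A of the flavanone is grown by a [4+2] on a preformed, enantiopure ring C. The 2-aryloxy vinylketene acetal A6 would add to the C5=C6 bond of the bromodihydropyranone A7. Dehydrobromination and loss of the alkoxy group would aromatise the adduct to the flavanone A8.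
- In favour: C2 would come from a catalytic asymmetric hetero-Diels–Alder reaction of an aryl aldehyde with a siloxydiene, a known reaction class. In precedent for the stereocentre the alternative is better than the chosen plan. The 5-OH/7-OMe pattern results directly, so no late selective demethylation is needed; on this point it is also better.
- Against: A6 is a crowded, hydrolytically labile tetra-oxygenated diene with uncertain geometry. A7 is a vinylogous ester and a weak dienophile, so forcing conditions are needed, under which ring C can open by β-elimination with loss of configuration at C2. After A8 the whole flavone must still be built on the aryl iodide, in the presence of a base-sensitive flavanone.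
- Comparison: structurally the chosen plan completes the flavone before the stereocentre exists, so the flavanone only meets acid and oxidant; the alternative carries C2 through many steps. Mechanistically the regiochemistry of such dienes with α-halo enones is as reliable as the polarity control of step 7, which makes the two equal. In step economy the alternative is clearly longer.

Key step: step 7

Assumption: the (R)-configured phosphoric acid of step 7 is taken to give the (2S) series; if the sense of induction is the opposite, its (S)-enantiomer is used with no other change.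
Remark: the descriptors were re-derived from the structures: C2 is S in 14 to 19, and 14 is (2S,4S), which is 2,4-cis.
Remark: 12 is sold as a stabilised solution and is freed of solvent and stabiliser just before use.

## Route

Step 1
Reactants: 1 2',4',6'-trihydroxyacetophenone
Product: 2 1-[2,4-bis(benzyloxy)-6-hydroxyphenyl]ethan-1-one
Conditions: BnBr (2.1 equiv), K2CO3, DMF, rt → 50 °C
Reagents that add atoms: benzyl bromide, BrCc1ccccc1
Why: Williamson ether synthesis; the hydroxyl hydrogen-bonded to the acetyl carbonyl is far less nucleophilic, so two equivalents of bromide etherify the para oxygen and one of the two equivalent ortho oxygens.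

Step 2
Reactants: 2 1-[2,4-bis(benzyloxy)-6-hydroxyphenyl]ethan-1-one; 3 4-fluorobenzaldehyde
Product: 4 (E)-1-[2,4-bis(benzyloxy)-6-hydroxyphenyl]-3-(4-fluorophenyl)prop-2-en-1-one
Conditions: KOH (50% aq), EtOH/THF, rt
Reagents that add atoms: none
Why: Claisen–Schmidt condensation; 3 cannot enolise and E1cB dehydration gives the E-enone, while room temperature keeps hydroxide and ethoxide from displacing the fluoride.

Step 3
Reactants: 4 (E)-1-[2,4-bis(benzyloxy)-6-hydroxyphenyl]-3-(4-fluorophenyl)prop-2-en-1-one
Product: 5 5,7-bis(benzyloxy)-2-(4-fluorophenyl)-4H-chromen-4-one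
Conditions: I2 (5 mol%), DMSO, 130 °C
Reagents that add atoms: none
Why: Iodine-catalysed oxidative cyclisation of a 2'-hydroxychalcone in DMSO (oxa-Michael closure, then iodination and loss of HI, DMSO being the terminal oxidant), a standard flavone synthesis that benzyl ethers and the aryl fluoride tolerate.

Step 4
Reactants: 5 5,7-bis(benzyloxy)-2-(4-fluorophenyl)-4H-chromen-4-one; 6 syringaldehyde
Product: 7 4-{4-[5,7-bis(benzyloxy)-4-oxo-4H-chromen-2-yl]phenoxy}-3,5-dimethoxybenzaldehyde
Conditions: K2CO3, DMSO, 130 °C
Reagents that add atoms: none
Why: Nucleophilic aromatic substitution; the fluorine is conjugated through C2''=C3'' to the C4'' carbonyl, so the Meisenheimer anion is a vinylogous enolate and fluoride is the best leaving group for an addition-limited substitution. The phenoxide of 6 is hindered and resonance-stabilised, hence DMSO and heat.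

Step 5
Reactants: 7 4-{4-[5,7-bis(benzyloxy)-4-oxo-4H-chromen-2-yl]phenoxy}-3,5-dimethoxybenzaldehyde
Product: 9 5,7-bis(benzyloxy)-2-[4-(4-hydroxy-2,6-dimethoxyphenoxy)phenyl]-4H-chromen-4-one, via aryl formate 8 (not isolated)
Conditions: mCPBA, CH2Cl2, 0 °C → rt; then Et3N, MeOH, rt
Reagents that add atoms: mCPBA (3-chloroperbenzoic acid), O=C(OO)c1cccc(Cl)c1
Why: Baeyer–Villiger oxidation of an aryl aldehyde (the peracid form of the Dakin oxidation); the electron-rich aryl group with its para-aryloxy donor migrates in preference to hydride and the formate 8 is cleaved by mild methanolysis. The flavone enone is too electron-poor for peracid epoxidation.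

Step 6
Reactants: 9 5,7-bis(benzyloxy)-2-[4-(4-hydroxy-2,6-dimethoxyphenoxy)phenyl]-4H-chromen-4-one
Product: 11 5-{4-[5,7-bis(benzyloxy)-4-oxo-4H-chromen-2-yl]phenoxy}-2-hydroxy-4,6-dimethoxybenzaldehyde, via salicyl alcohol 10 (not isolated)
Conditions: MgCl2, Et3N, (CH2O)n, MeCN, reflux
Reagents that add atoms: paraformaldehyde (as formaldehyde), C=O
Why: Magnesium-mediated ortho-formylation of a phenol (Casnati–Skattebøl reaction); the magnesium phenoxide delivers formaldehyde to the ortho carbon through a chelate and a second formaldehyde oxidises the benzylic alkoxide of 10 by hydride transfer. The two ortho positions of 9 are equivalent and no other free phenol is present, so only one aldehyde can form.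

Step 7
Reactants: 11 5-{4-[5,7-bis(benzyloxy)-4-oxo-4H-chromen-2-yl]phenoxy}-2-hydroxy-4,6-dimethoxybenzaldehyde; 12 4-vinylphenol
Product: 14 (2S,4S)-6-{4-[5,7-bis(benzyloxy)-4-oxo-4H-chromen-2-yl]phenoxy}-2-(4-hydroxyphenyl)-4,5,7-trimethoxychromane (the 2,4-cis 4-methoxyflavan), via dimethyl acetal 13 (not isolated)
Conditions: HC(OMe)3 (3 equiv), (R)-3,3'-bis(2,4,6-triisopropylphenyl)-1,1'-binaphthyl-2,2'-diyl hydrogen phosphate (10 mol%), 5 Å MS, toluene, 0 °C, 1 h; then 12 (2 equiv) by syringe pump, −20 °C → rt
Reagents that add atoms: trimethyl orthoformate, COC(OC)OC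
Why: Proposed new method: the phosphoric acid first catalyses acetal exchange of 11 with the orthoformate to 13 and then ionises 13 to an O-methyl oxocarbenium phenol, that is a 4-methoxy ortho-quinone methide which the ring oxygen and the two methoxy groups of ring A make persistent enough to be intercepted; the closest known reaction types are the Sc(OTf)3-catalysed three-component union of salicylaldehydes, trimethyl orthoformate and styrenes to racemic 4-alkoxyflavans and the chiral phosphoric acid-catalysed [4+2] additions of ortho-quinone methides to hydroxystyrenes, and the proposal merges the two. The electron-rich styrene 12 adds in an asynchronous inverse-electron-demand hetero-Diels–Alder reaction: its CH2 terminus bonds to C4, and the benzylic carbon, which takes on para-quinone-methide-like cationic character, is captured by the phenolic oxygen. Ring C thus closes as a six-membered ring by [4+2] cycloaddition (in the stepwise limit by 6-exo-trig capture of the benzylic cation by O1). C2 is controlled by the catalyst: the P–OH binds the quinone methide oxygen and the P=O accepts a hydrogen bond from the 4'-OH of 12, so the styrene is held in the pocket of the 3,3'-aryl groups and only one of its faces reaches C4 and O1. C4 is controlled by the substrate through an endo-like approach that places methoxy and aryl both pseudo-equatorial (2,4-cis), and this centre is erased at step 9 in any case. Regiochemistry is secured by the polarity match between the nucleophilic CH2 of 12 and the electrophilic C4. A single ring oxygen is secured by the methyl ether on the other ortho oxygen of 11. Chemoselectivity over cationic oligomerisation of 12 is addressed by the weak acid, the low temperature and the slow addition of 12 to preformed 13, the benzyl-protected flavone being a spectator apart from the basicity of its carbonyl group.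

Step 8
Reactants: 14 (2S,4S)-6-{4-[5,7-bis(benzyloxy)-4-oxo-4H-chromen-2-yl]phenoxy}-2-(4-hydroxyphenyl)-4,5,7-trimethoxychromane
Product: 15 4-[(2S,4S)-6-{4-[5,7-bis(benzyloxy)-4-oxo-4H-chromen-2-yl]phenoxy}-4,5,7-trimethoxychroman-2-yl]phenyl acetate
Conditions: Ac2O, pyridine, DMAP (cat.), CH2Cl2, 0 °C → rt
Reagents that add atoms: acetic anhydride, CC(=O)OC(C)=O
Why: DMAP-catalysed O-acylation of the only free hydroxyl; the acetate lowers the donor power of ring B so that C2–H is protected against hydride abstraction and ionisation in steps 9 and 10.

Step 9
Reactants: 15 4-[(2S,4S)-6-{4-[5,7-bis(benzyloxy)-4-oxo-4H-chromen-2-yl]phenoxy}-4,5,7-trimethoxychroman-2-yl]phenyl acetate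
Product: 17 4-[(2S)-6-{4-[5,7-bis(benzyloxy)-4-oxo-4H-chromen-2-yl]phenoxy}-5,7-dimethoxy-4-oxochroman-2-yl]phenyl acetate, via methyl hemiketal 16 (not isolated)
Conditions: DDQ (1.2 equiv), CH2Cl2/pH 7 buffer (10:1), 0 °C → rt
Reagents that add atoms: water, O
Why: DDQ oxidation of an electron-rich benzylic methyl ether, the same hydride abstraction that cleaves p-methoxybenzyl ethers; the pseudo-axial C4–H gives an oxocarbenium ion stabilised by the methoxy group and ring A, water adds to give 16 and methanol is lost. C2–H sits on the electron-poorer acetoxyphenyl carbinol ether and is not involved, so its configuration is kept.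

Step 10
Reactants: 17 4-[(2S)-6-{4-[5,7-bis(benzyloxy)-4-oxo-4H-chromen-2-yl]phenoxy}-5,7-dimethoxy-4-oxochroman-2-yl]phenyl acetate
Product: 19 (2S)-6-[4-(5,7-dihydroxy-4-oxo-4H-chromen-2-yl)phenoxy]-5-hydroxy-2-(4-hydroxyphenyl)-7-methoxychroman-4-one (CNP0269971.1), via 4'-acetate 18 (not isolated)
Conditions: BCl3 (8 equiv), C6HMe5 (6 equiv), CH2Cl2, −78 → 0 °C; then MeOH, 0 → 40 °C
Reagents that add atoms: none
Why: Lewis acid ether cleavage with BCl3: with pentamethylbenzene as a non-basic cation scavenger both benzyl ethers fall at low temperature, and on warming only the methyl ether peri to the C4 carbonyl is cleaved through a six-membered boron chelate, the unchelated C7 methyl ether remaining. The methanol quench frees HCl, which transesterifies the aryl acetate of 18 without base, so C2 never meets conditions that open ring C.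

## Compound list

1 | 2',4',6'-trihydroxyacetophenone | CC(=O)c1c(O)cc(O)cc1O | starting material
2 | 1-[2,4-bis(benzyloxy)-6-hydroxyphenyl]ethan-1-one | CC(=O)c1c(O)cc(OCc2ccccc2)cc1OCc1ccccc1 | intermediate
3 | 4-fluorobenzaldehyde | O=Cc1ccc(F)cc1 | starting material
4 | (E)-1-[2,4-bis(benzyloxy)-6-hydroxyphenyl]-3-(4-fluorophenyl)prop-2-en-1-one | O=C(/C=C/c1ccc(F)cc1)c1c(O)cc(OCc2ccccc2)cc1OCc1ccccc1 | intermediate
5 | 5,7-bis(benzyloxy)-2-(4-fluorophenyl)-4H-chromen-4-one | O=c1cc(-c2ccc(F)cc2)oc2cc(OCc3ccccc3)cc(OCc3ccccc3)c12 | intermediate
6 | syringaldehyde (4-hydroxy-3,5-dimethoxybenzaldehyde) | COc1cc(C=O)cc(OC)c1O | starting material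
7 | 4-{4-[5,7-bis(benzyloxy)-4-oxo-4H-chromen-2-yl]phenoxy}-3,5-dimethoxybenzaldehyde | COc1cc(C=O)cc(OC)c1Oc1ccc(-c2cc(=O)c3c(OCc4ccccc4)cc(OCc4ccccc4)cc3o2)cc1 | intermediate
8 | 4-{4-[5,7-bis(benzyloxy)-4-oxo-4H-chromen-2-yl]phenoxy}-3,5-dimethoxyphenyl formate (formed in the flask, not isolated) | COc1cc(OC=O)cc(OC)c1Oc1ccc(-c2cc(=O)c3c(OCc4ccccc4)cc(OCc4ccccc4)cc3o2)cc1 | intermediate
9 | 5,7-bis(benzyloxy)-2-[4-(4-hydroxy-2,6-dimethoxyphenoxy)phenyl]-4H-chromen-4-one | COc1cc(O)cc(OC)c1Oc1ccc(-c2cc(=O)c3c(OCc4ccccc4)cc(OCc4ccccc4)cc3o2)cc1 | intermediate
10 | 5,7-bis(benzyloxy)-2-{4-[4-hydroxy-3-(hydroxymethyl)-2,6-dimethoxyphenoxy]phenyl}-4H-chromen-4-one (formed in the flask, not isolated) | COc1cc(O)c(CO)c(OC)c1Oc1ccc(-c2cc(=O)c3c(OCc4ccccc4)cc(OCc4ccccc4)cc3o2)cc1 | intermediate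
11 | 5-{4-[5,7-bis(benzyloxy)-4-oxo-4H-chromen-2-yl]phenoxy}-2-hydroxy-4,6-dimethoxybenzaldehyde | COc1cc(O)c(C=O)c(OC)c1Oc1ccc(-c2cc(=O)c3c(OCc4ccccc4)cc(OCc4ccccc4)cc3o2)cc1 | intermediate
12 | 4-vinylphenol | C=Cc1ccc(O)cc1 | starting material
13 | 5,7-bis(benzyloxy)-2-{4-[3-(dimethoxymethyl)-4-hydroxy-2,6-dimethoxyphenoxy]phenyl}-4H-chromen-4-one (formed in the flask, not isolated) | COc1cc(O)c(C(OC)OC)c(OC)c1Oc1ccc(-c2cc(=O)c3c(OCc4ccccc4)cc(OCc4ccccc4)cc3o2)cc1 | intermediate
14 | (2S,4S)-6-{4-[5,7-bis(benzyloxy)-4-oxo-4H-chromen-2-yl]phenoxy}-2-(4-hydroxyphenyl)-4,5,7-trimethoxychromane | COc1cc2c(c(OC)c1Oc1ccc(-c3cc(=O)c4c(OCc5ccccc5)cc(OCc5ccccc5)cc4o3)cc1)[C@@H](OC)C[C@@H](c1ccc(O)cc1)O2 | intermediate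
15 | 4-[(2S,4S)-6-{4-[5,7-bis(benzyloxy)-4-oxo-4H-chromen-2-yl]phenoxy}-4,5,7-trimethoxychroman-2-yl]phenyl acetate | COc1cc2c(c(OC)c1Oc1ccc(-c3cc(=O)c4c(OCc5ccccc5)cc(OCc5ccccc5)cc4o3)cc1)[C@@H](OC)C[C@@H](c1ccc(OC(C)=O)cc1)O2 | intermediate
16 | 4-[(2S)-6-{4-[5,7-bis(benzyloxy)-4-oxo-4H-chromen-2-yl]phenoxy}-4-hydroxy-4,5,7-trimethoxychroman-2-yl]phenyl acetate, C4 unassigned (formed in the flask, not isolated) | COc1cc2c(c(OC)c1Oc1ccc(-c3cc(=O)c4c(OCc5ccccc5)cc(OCc5ccccc5)cc4o3)cc1)C(O)(OC)C[C@@H](c1ccc(OC(C)=O)cc1)O2 | intermediate
17 | 4-[(2S)-6-{4-[5,7-bis(benzyloxy)-4-oxo-4H-chromen-2-yl]phenoxy}-5,7-dimethoxy-4-oxochroman-2-yl]phenyl acetate | COc1cc2c(c(OC)c1Oc1ccc(-c3cc(=O)c4c(OCc5ccccc5)cc(OCc5ccccc5)cc4o3)cc1)C(=O)C[C@@H](c1ccc(OC(C)=O)cc1)O2 | intermediate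
18 | 4-[(2S)-6-[4-(5,7-dihydroxy-4-oxo-4H-chromen-2-yl)phenoxy]-5-hydroxy-7-methoxy-4-oxochroman-2-yl]phenyl acetate (formed in the flask, not isolated) | COc1cc2c(c(O)c1Oc1ccc(-c3cc(=O)c4c(O)cc(O)cc4o3)cc1)C(=O)C[C@@H](c1ccc(OC(C)=O)cc1)O2 | intermediate
19 | (2S)-6-[4-(5,7-dihydroxy-4-oxo-4H-chromen-2-yl)phenoxy]-5-hydroxy-2-(4-hydroxyphenyl)-7-methoxychroman-4-one (CNP0269971.1) | COc1cc2c(c(O)c1Oc1ccc(-c3cc(=O)c4c(O)cc(O)cc4o3)cc1)C(=O)C[C@@H](c1ccc(O)cc1)O2 | target

## Step count and least certain steps

Total step count: 10. Longest linear sequence: 10 steps (1 to 19); 3, 6 and 12 are purchased and enter at steps 2, 4 and 7.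

Step 7 (the one step that goes beyond known chemistry). The most likely failure is poor facial selectivity, because the basic flavone carbonyl can bind the catalyst and an achiral acid-catalysed background pathway can compete. The second is cationic oligomerisation of 12 outrunning the cycloaddition if the acetal ionises slowly. Fallback: setting out from 11 and 12, the known racemic three-component reaction (Sc(OTf)3 10 mol%, HC(OMe)3, CH2Cl2, rt) should give the racemic cis-4-methoxyflavan, which contains 14 and its (2R,4R) enantiomer F1. Preparative chromatography on a chiral stationary phase then separates the two, and the route is rejoined at 14. The source of chirality changes from catalysis to resolution.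

Step 4. The substitution may stall, since a hindered, resonance-stabilised phenoxide meets a fluoride activated only through a vinylogous carbonyl, and long heating with carbonate may begin to degrade 6 and the flavone. Fallback: the ether is made before the flavone, on the far more activated 3. Setting out from 3 and 2:
- purchased 4-bromo-2,6-dimethoxyphenol F2 and 3 (K2CO3, DMF, 120 °C) should give 4-(4-bromo-2,6-dimethoxyphenoxy)benzaldehyde F3;
- Claisen–Schmidt condensation of F3 with 2 should give the bromo chalcone F4;
- I2/DMSO should give the bromo diaryl ether flavone F5;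
- palladium-catalysed hydroxylation of the aryl bromide (Pd2(dba)3, t-BuXPhos, KOH, dioxane/H2O, 80 °C, acidic work-up) should give the phenol, rejoining the route at 9.
Compounds 5, 7 and 8 are bypassed and the step count is unchanged.

Step 9. Over-oxidation is the main risk: the oxocarbenium ion may lose a proton to the 4-methoxy-2H-chromene, and a second hydride abstraction at C2 would aromatise ring C and destroy the stereocentre; direct hydride abstraction at C2 is a lesser risk. Fallback: setting out from 15, acid solvolysis (PPTS, THF/H2O, 40 °C) should give the flavan-4-ol F6 as a mixture of C4 epimers, and Dess–Martin periodinane (NaHCO3, CH2Cl2, rt) oxidises it to the ketone, rejoining the route at 17. The oxidation then acts on an alcohol and no cation is formed in the presence of an oxidant.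

Step 10. The long exposure to excess BCl3 needed for complete debenzylation may cause Lewis-acid-promoted opening of ring C with erosion of the enantiomeric purity, C-benzylation by escaped benzyl cations, or partial loss of the C7 methyl ether. Fallback: setting out from 17, hydrogenolysis (H2, Pd/C, EtOAc/THF, rt) removes the benzyl groups to give the dihydroxyflavone acetate F7. A short, low-temperature BCl3 treatment (3 equiv, CH2Cl2, −40 → 0 °C) then cleaves only the chelated C5 methyl ether and rejoins the route at 18, which methanolic HCl converts into 19.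

## Further compounds

F1 | step 7 | (2R,4R)-6-{4-[5,7-bis(benzyloxy)-4-oxo-4H-chromen-2-yl]phenoxy}-2-(4-hydroxyphenyl)-4,5,7-trimethoxychromane, the enantiomer that accompanies 14 in the racemate | COc1cc2c(c(OC)c1Oc1ccc(-c3cc(=O)c4c(OCc5ccccc5)cc(OCc5ccccc5)cc4o3)cc1)[C@H](OC)C[C@H](c1ccc(O)cc1)O2
F2 | step 4 | 4-bromo-2,6-dimethoxyphenol (purchased) | COc1cc(Br)cc(OC)c1O
F3 | step 4 | 4-(4-bromo-2,6-dimethoxyphenoxy)benzaldehyde | COc1cc(Br)cc(OC)c1Oc1ccc(C=O)cc1
F4 | step 4 | (E)-1-[2,4-bis(benzyloxy)-6-hydroxyphenyl]-3-[4-(4-bromo-2,6-dimethoxyphenoxy)phenyl]prop-2-en-1-one | O=C(/C=C/c1ccc(Oc2c(OC)cc(Br)cc2OC)cc1)c1c(O)cc(OCc2ccccc2)cc1OCc1ccccc1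
F5 | step 4 | 5,7-bis(benzyloxy)-2-[4-(4-bromo-2,6-dimethoxyphenoxy)phenyl]-4H-chromen-4-one | COc1cc(Br)cc(OC)c1Oc1ccc(-c2cc(=O)c3c(OCc4ccccc4)cc(OCc4ccccc4)cc3o2)cc1
F6 | step 9 | 4-[(2S)-6-{4-[5,7-bis(benzyloxy)-4-oxo-4H-chromen-2-yl]phenoxy}-4-hydroxy-5,7-dimethoxychroman-2-yl]phenyl acetate, mixture of C4 epimers | COc1cc2c(c(OC)c1Oc1ccc(-c3cc(=O)c4c(OCc5ccccc5)cc(OCc5ccccc5)cc4o3)cc1)C(O)C[C@@H](c1ccc(OC(C)=O)cc1)O2
F7 | step 10 | 4-[(2S)-6-[4-(5,7-dihydroxy-4-oxo-4H-chromen-2-yl)phenoxy]-5,7-dimethoxy-4-oxochroman-2-yl]phenyl acetate | COc1cc2c(c(OC)c1Oc1ccc(-c3cc(=O)c4c(O)cc(O)cc4o3)cc1)C(=O)C[C@@H](c1ccc(OC(C)=O)cc1)O2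
A1 | alternative 1 | 2-(ethynyloxy)-1,3-dimethoxy-5-(methoxymethoxy)benzene | C#COc1c(OC)cc(OCOC)cc1OC
A2 | alternative 1 | methyl coumalate (methyl 2-oxo-2H-pyran-5-carboxylate) | COC(=O)C1=COC(=O)C=C1
A3 | alternative 1 | methyl 4-[2,6-dimethoxy-4-(methoxymethoxy)phenoxy]benzoate | COCOc1cc(OC)c(Oc2ccc(C(=O)OC)cc2)c(OC)c1
A4 | alternative 2 | 5-[2-(6-{4-[4-(benzyloxy)-2,6-dimethoxyphenoxy]phenyl}-4-oxo-4H-pyran-2-yl)-1-hydroxyethylidene]-2,2-dimethyl-1,3-dioxane-4,6-dione | COc1cc(OCc2ccccc2)cc(OC)c1Oc1ccc(-c2cc(=O)cc(CC(O)=C3C(=O)OC(C)(C)OC3=O)o2)cc1
A5 | alternative 2 | 2-{4-[4-(benzyloxy)-2,6-dimethoxyphenoxy]phenyl}-5,7-dihydroxy-4H-chromen-4-one | COc1cc(OCc2ccccc2)cc(OC)c1Oc1ccc(-c2cc(=O)c3c(O)cc(O)cc3o2)cc1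
A6 | alternative 3 | [2-(4-iodophenoxy)-1,3-dimethoxybuta-1,3-dien-1-yl]oxy(trimethyl)silane, alkene geometry unassigned | C=C(OC)C(Oc1ccc(I)cc1)=C(OC)O[Si](C)(C)C
A7 | alternative 3 | (2S)-2-[4-(benzyloxy)phenyl]-5-bromo-2,3-dihydro-4H-pyran-4-one | O=C1C[C@@H](c2ccc(OCc3ccccc3)cc2)OC=C1Br
A8 | alternative 3 | (2S)-2-[4-(benzyloxy)phenyl]-5-hydroxy-6-(4-iodophenoxy)-7-methoxychroman-4-one | COc1cc2c(c(O)c1Oc1ccc(I)cc1)C(=O)C[C@@H](c1ccc(OCc3ccccc3)cc1)O2
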